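A direct plan would take 4-hydroxy-6-phenyl-2H-pyran-2-one A1, convert A1 under Mitsunobu conditions into its 4-O-prenyl ether, 4-[(3-methylbut-2-en-1-yl)oxy]-6-phenyl-2H-pyran-2-one A2, heat A2 so that a Claisen shift would give 4-hydroxy-3-(2-methylbut-3-en-2-yl)-6-phenyl-2H-pyran-2-one A3, and esterify A3 with 3-hydroxy-3-methylbutanoic acid A4 and a carbodiimide to reach the target.
Its weakest steps would be:
- the O-prenylation of A1, because the pyranone anion is ambident (O4, O2, C3) and regioisomeric ethers and C-prenyl products would be expected;
- the [3,3] shift of A2, because it would have to build the quaternary carbon at about 110 °C while the freed acidic 4-OH lies next to the new vinyl group (closure to a dihydrofuran) and ionisation of the ether would give the linear C-prenyl isomer;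
- the esterification of A3, because the 4-OH would be a weakly nucleophilic vinylogous acid beside the quaternary carbon and A4 would carry an unprotected tertiary alcohol (N-acylurea, β-lactone, oligoester).

The pyran ring would be built as its 4H-pyran-4-one isomer and then transposed. The key disconnection cuts the O4–acyl bond together with an O2–methyl bond and leads back to a 2-methoxy-4H-pyran-4-one, closed from an acyclic alkynyl β-keto ester whose quaternary carbon is bought. The key step exploits the vinylogous ester O2–C2=C3–C4=O4 of that ring: an acyl iodide acylates the C4 carbonyl oxygen, open on its C5–H side, and iodide removes the methyl group, so the hindered enol ester and the lactone carbonyl appear in one operation. No ambident O-alkylation, no sigmatropic shift and no free hindered 4-hydroxyl occur.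

Key step: step 4

Remark: the target is achiral, so no stereocentre needs control. The side-chain tertiary alkoxide is assumed to expel the pyranone with β-lactone formation, so no basic step is used once the ester is in place.

Step 1
Reactants: 1 3-phenylprop-2-ynoic acid; 2 methyl 3,3-dimethylpent-4-enoate
Product: 4 methyl 2-(2-methylbut-3-en-2-yl)-3-oxo-5-phenylpent-4-ynoate (racemic), via 3-phenylprop-2-ynoyl chloride 3 (not isolated)
Conditions: 1, (COCl)2 (1.2 equiv), DMF (cat.), CH2Cl2, 0 °C → rt, evaporate; then 2 (2.1 equiv), LiN(i-Pr)2 (2.1 equiv), THF, −78 °C, slow addition of 3; AcOH, −78 °C → rt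
Reagents that add atoms: none
Why: Crossed Claisen condensation (C-acylation of a lithium ester enolate by an acid chloride), in which the ynoyl chloride should react at its carbonyl carbon at −78 °C, the second equivalent of enolate takes up the acidic proton of the product, and the new stereocentre is formed racemic and is erased in step 2.

Step 2
Reactants: 4 methyl 2-(2-methylbut-3-en-2-yl)-3-oxo-5-phenylpent-4-ynoate
Product: 5 2-methoxy-3-(2-methylbut-3-en-2-yl)-6-phenyl-4H-pyran-4-one
Conditions: Ph3PAuNTf2 (2 mol%), dry CH2Cl2, rt
Reagents that add atoms: none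
Why: Ph3PAuNTf2-catalysed 6-endo-dig cyclisation of an alkynyl β-keto ester (carbonyl-oxygen addition to a π-activated alkyne), in which the ester carbonyl oxygen should add to C6, which is β to the ketone and benzylic, and loss of the C3 proton with protodeauration should give the 4H-pyran-4-one with the methyl group still on O2 and no stereocentre left.

Step 3
Reactants: 6 3-hydroxy-3-methylbutanoic acid
Product: 8 3-methyl-3-[(triethylsilyl)oxy]butanoyl chloride, via triethylsilyl 3-methyl-3-[(triethylsilyl)oxy]butanoate 7 (not isolated)
Conditions: Et3SiOTf (2.2 equiv), 2,6-lutidine (2.5 equiv), CH2Cl2, 0 °C; pentane, filter, evaporate; then (COCl)2 (1.1 equiv), DMF (cat.), CH2Cl2, 0 °C → rt; Et3SiCl removed at 0.1 mbar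
Reagents that add atoms: triethylsilyl trifluoromethanesulfonate, CC[Si](CC)(CC)OS(=O)(=O)C(F)(F)F; oxalyl chloride, O=C(Cl)C(=O)Cl
Why: Silylation of both hydroxyl functions by a silyl triflate, followed by conversion of the silyl ester into the acid chloride with oxalyl chloride/DMF (Vilsmeier-type chloride transfer under neutral conditions), should leave the hindered tertiary silyl ether untouched; no stereocentre is involved.

Step 4
Reactants: 5 2-methoxy-3-(2-methylbut-3-en-2-yl)-6-phenyl-4H-pyran-4-one; 8 3-methyl-3-[(triethylsilyl)oxy]butanoyl chloride
Product: 10 3-(2-methylbut-3-en-2-yl)-2-oxo-6-phenyl-2H-pyran-4-yl 3-methyl-3-[(triethylsilyl)oxy]butanoate, via 3-methyl-3-[(triethylsilyl)oxy]butanoyl iodide 9 (not isolated)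
Conditions: 8 (1.5 equiv), NaI (1.6 equiv), dry MeCN, 0 °C, 15 min; then 5, 0 °C → rt, dark, argon; cold aq. NaHCO3/Na2S2O3 work-up
Reagents that add atoms: none
Why: Proposed new method: the acyl iodide 9, formed from 8 and NaI, should acylate the only nucleophilic heteroatom of 5, the C4 carbonyl oxygen of the vinylogous ester O2–C2=C3–C4=O4, to give a 4-acyloxy-2-methoxypyrylium iodide, and iodide should then attack the O-methyl carbon in an SN2 step, which releases iodomethane and the neutral 2H-pyran-2-one. The closest known reaction types are the Hilbert–Johnson reaction of 2-alkoxypyrimidines and the cleavage of methyl esters and ethers by acyl iodides or iodotrimethylsilane, here relayed through the ring. No ring is closed and no stereocentre is formed; the 4H-pyran-4-one is converted into the 2H-pyran-2-one by this oxygen-to-oxygen transposition. The step needs O-acylation in place of C5-acylation and demethylation in place of loss of the acyl group: the carbonyl lone pair on the C5–H side is unhindered although C3 carries the quaternary substituent, and loss of iodomethane is the only irreversible exit from the ion pair. The C3 substituent also shields C4 from ipso attack by iodide, and the triethylsilyl ether keeps the acyl halide from closing to the β-lactone.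

Step 5
Reactants: 10 3-(2-methylbut-3-en-2-yl)-2-oxo-6-phenyl-2H-pyran-4-yl 3-methyl-3-[(triethylsilyl)oxy]butanoate
Product: 11 3-(2-methylbut-3-en-2-yl)-2-oxo-6-phenyl-2H-pyran-4-yl 3-hydroxy-3-methylbutanoate (target, achiral)
Conditions: HF·pyridine, THF, 0 °C → rt (plastic vessel); pH 7 phosphate buffer work-up
Reagents that add atoms: none
Why: Fluoride-driven cleavage of the tertiary triethylsilyl ether (formation of the strong Si–F bond) in an acidic, buffered medium should free the alcohol without ever generating the tertiary alkoxide, and the achiral target results.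

Compound list
1 | 3-phenylprop-2-ynoic acid | O=C(O)C#Cc1ccccc1 | starting material
2 | methyl 3,3-dimethylpent-4-enoate | COC(=O)CC(C)(C)C=C | starting material
3 | 3-phenylprop-2-ynoyl chloride | O=C(Cl)C#Cc1ccccc1 | intermediate
4 | methyl 2-(2-methylbut-3-en-2-yl)-3-oxo-5-phenylpent-4-ynoate (racemic) | COC(=O)C(C(C)(C)C=C)C(=O)C#Cc1ccccc1 | intermediate
5 | 2-methoxy-3-(2-methylbut-3-en-2-yl)-6-phenyl-4H-pyran-4-one | COC1=C(C(C)(C)C=C)C(=O)C=C(c2ccccc2)O1 | intermediate
6 | 3-hydroxy-3-methylbutanoic acid | CC(C)(O)CC(=O)O | starting material
7 | triethylsilyl 3-methyl-3-[(triethylsilyl)oxy]butanoate | CC[Si](CC)(CC)OC(=O)CC(C)(C)O[Si](CC)(CC)CC | intermediate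
8 | 3-methyl-3-[(triethylsilyl)oxy]butanoyl chloride | CC[Si](CC)(CC)OC(C)(C)CC(=O)Cl | intermediate
9 | 3-methyl-3-[(triethylsilyl)oxy]butanoyl iodide | CC[Si](CC)(CC)OC(C)(C)CC(=O)I | intermediate
10 | 3-(2-methylbut-3-en-2-yl)-2-oxo-6-phenyl-2H-pyran-4-yl 3-methyl-3-[(triethylsilyl)oxy]butanoate | C=CC(C)(C)c1c(OC(=O)CC(C)(C)O[Si](CC)(CC)CC)cc(-c2ccccc2)oc1=O | intermediate
11 | 3-(2-methylbut-3-en-2-yl)-2-oxo-6-phenyl-2H-pyran-4-yl 3-hydroxy-3-methylbutanoate (achiral) | C=CC(C)(C)c1c(OC(=O)CC(C)(C)O)cc(-c2ccccc2)oc1=O | target

Total step count: 5. Longest linear sequence: 4 (steps 1, 2, 4, 5); step 3 prepares the acyl donor.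

Steps most likely to fail

Step 4. The acyl-pyrylium ion pair may fall back to its components faster than iodide removes the methyl group, or the acyl iodide may attack its own silyl ether, so that the methoxy-pyranone is recovered or silylated. The fallback uses known chemistry and sets out from 5. Halide demethylation of the vinylogous methyl ester with LiI in ethyl acetate at reflux, then cold dilute HCl, should give 4-hydroxy-3-(2-methylbut-3-en-2-yl)-6-phenyl-2H-pyran-2-one F1. O-acylation of F1 with the acid chloride 8 and pyridine in CH2Cl2 at −20 °C, where the blocked C3 allows only O-acylation, would come back to the route at 10.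

Step 2. The terminal alkene may compete with the ester carbonyl oxygen for the alkyne activated by Ph3PAuNTf2 (enyne cycloisomerisation), or traces of water may hydrate the ynone. The fallback sets out from 4. Conjugate addition of diethylamine to the ynone (EtOH, rt) should give methyl (4E)-5-(diethylamino)-2-(2-methylbut-3-en-2-yl)-3-oxo-5-phenylpent-4-enoate F2. Acid-induced ring closure of F2 by addition–elimination (CF3CO2H, CH2Cl2), in which the ester carbonyl oxygen displaces diethylamine, would come back to the route at 5.

Step 1. C-acylation of the neopentyl-type enolate may be slow, so that O-acylation of the product enolate or conjugate addition to the ynone takes over. The fallback sets out from 2. Aldol addition of its lithium enolate to commercial 3-phenylprop-2-ynal (THF, −78 °C) should give methyl 3-hydroxy-2-(2-methylbut-3-en-2-yl)-5-phenylpent-4-ynoate F3, as a mixture of diastereomers. Oxidation of the propargylic alcohol of F3 with Dess–Martin periodinane would come back to the route at 4.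

Further compounds
F1 | step 4 | 4-hydroxy-3-(2-methylbut-3-en-2-yl)-6-phenyl-2H-pyran-2-one | C=CC(C)(C)c1c(O)cc(-c2ccccc2)oc1=O
F2 | step 2 | methyl (4E)-5-(diethylamino)-2-(2-methylbut-3-en-2-yl)-3-oxo-5-phenylpent-4-enoate (racemic) | CCN(CC)/C(c1ccccc1)=C/C(=O)C(C(=O)OC)C(C)(C)C=C
F3 | step 1 | methyl 3-hydroxy-2-(2-methylbut-3-en-2-yl)-5-phenylpent-4-ynoate (racemic mixture of diastereomers) | COC(=O)C(C(C)(C)C=C)C(O)C#Cc1ccccc1
A1 | direct plan | 4-hydroxy-6-phenyl-2H-pyran-2-one | O=c1cc(O)cc(-c2ccccc2)o1
A2 | direct plan | 4-[(3-methylbut-2-en-1-yl)oxy]-6-phenyl-2H-pyran-2-one | CC(C)=CCOc1cc(-c2ccccc2)oc(=O)c1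
A3 | direct plan | 4-hydroxy-3-(2-methylbut-3-en-2-yl)-6-phenyl-2H-pyran-2-one | C=CC(C)(C)c1c(O)cc(-c2ccccc2)oc1=O
A4 | direct plan | 3-hydroxy-3-methylbutanoic acid | CC(C)(O)CC(=O)O
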